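Atom numbering used throughout: each half is numbered as a cembrane (C1–C14 around the carbocycle, C15 the lactone α-carbon, C16 the lactone carbonyl, C17 the linker CH2, C18–C20 the methyls on C4, C8 and C12); primed numbers belong to the half whose C15' carries OH. Compound numbers 1–36 are those of the compound list.

## Analysis of the target

Target 36 consists of two cembrane-type halves. Each half is a 14-membered carbocycle (ring A, ring C) with a δ-lactone (ring B, ring D) fused trans across C1 and C3, an (E)-trisubstituted C7=C8 olefin, a trans-(11S,12S) trisubstituted epoxide and a tertiary carbinol at C4 next to the lactone oxygen on C3. The halves are joined by the C17–C17' bond, so that C15–C17–C17'–C15' is a four-carbon chain between the two lactone α-carbons. Of the twelve stereocentres, ten are pairwise identical (1R,3S,4S,11S,12S in both halves). The halves differ only at the lactone α-carbon: C15 carries H with C17 trans to C14, whereas C15' carries OH anti to C14' with C17' cis to C14'. Sensitive groups are the two trisubstituted epoxides (acid, Lewis acid, transannular opening), the monoacylated C3/C4 diols (acyl shift), the epimerisable C15–H and the trisubstituted olefins, which rule out undirected electrophilic oxidants. The difficulty lies in two 14-membered rings, in stereocentres that are remote from each other (C1, C3/C4, C11/C12) on a flexible ring, and in a dimer that is symmetric except at one pair of atoms. The strategy rests on that near-symmetry: once the C15/C15' difference is removed, the C15–C17–C17'–C15' bridge with the C16 and C16' carbonyls tied to O3 and O3' is a buta-1,3-diyne that has taken up two molecules of carbon monoxide, each delivered by the hydroxyl on C3 or C3'.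

## Retrosynthetic reasoning

36 ⇒ 35 ⇒ 34 ⇒ 32. The two α-stereocentres and the saturated bridge are removed first, which leads back to the C2-symmetric (E,E)-diene bis-lactone 32. Forward, one conjugate hydride addition to the dienedioate gives a single ester enolate equivalent that is hydroxylated (34). A second conjugate reduction (35) and an equilibration at C15 give 36. The cut is made here because the first reduction desymmetrises a symmetric precursor by reactivity alone, the doubly conjugated system being more electrophilic than the enoate it leaves behind.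

32 ⇒ 29 + two molecules of carbon monoxide 30. Four bonds are cut, C15–C16 and C16–O3 in each half, which opens rings B and D and leaves diyne tetraol 29. This is the only disconnection that removes both lactones and exposes the bridge as one functional group. Forward, palladium has to join each C3 hydroxyl, one CO and the nearer alkyne carbon, with the carbonyl on C15 and not on C17.

29 ⇒ two molecules of 28. The C17–C17' bond is cut in the middle of the diyne. An oxidative alkyne homocoupling makes it without any differentiation of the halves, so only one monomer has to be made.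

28 ⇒ 26 + 27 ⇒ 25. The terminal alkyne is traced to a lactol that holds C15 at the aldehyde level and O3 in masked form. The lactol comes from γ-lactone 25, in which C15 is the carbonyl bound to O3. A route through the six-membered lactone followed by removal of C16 was not taken, because a glycol cleavage on the way would also cut the C3–C4 diol of ring A.

25 ⇒ 24 ⇒ 23. Ring A is opened at C13–C14, the only ring bond that is CH2–CH2, unconjugated and remote from a stereocentre-forming event. Forward, ring-closing metathesis of two vinyl groups and a hydrogen-transfer reduction that spares trisubstituted olefins are needed.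

23 ⇒ 22 ⇒ 18 + 21 (21 from 19 and 20). The C1–C14 bond is cut next to the lactone carbonyl. Alkylation of the γ-lactone enolate anti to the C3 substituent sets C1 trans to C3, which is the relationship of 36. The two-carbon selenide 21 serves as a vinyl cation equivalent.

18 ⇒ 17 ⇒ 16 ⇒ 15 ⇒ 14. The vinyl epoxide is traced to an epoxy aldehyde and an epoxy alcohol, and the latter to the E-allylic alcohol 15, so that C11 and C12 are set by reagent-controlled epoxidation. 15 comes from 14 by allylic oxidation of the terminal E-methyl group.

14 ⇒ 13 ⇒ 10 + 11 (through 12). The C1–C2 bond and the lactone C–O bond are cut. Forward, the cis-epoxy alcohol 10 rearranges to the terminal epoxide 12 with inversion at C3, and the malonate 11 opens 12 at C2 and lactonises. The 3S,4S diol corresponds to anti opening of a Z-derived epoxide, which is why a 2Z olefin is required.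

10 ⇒ 9 ⇒ 7 ⇒ 3 + 6; 6 ⇒ 5 ⇒ 4; 3 ⇒ 1 + 2. The epoxide is removed to give (2Z,6E)-farnesol 9. The chain is cut at the doubly allylic C9–C10 bond into an allylic sulfone 3 and an allylic bromide 6, which derives from neryl acetate 4. The 2Z and 6E olefins are thus taken from 4 and from the selectivity of the allylic oxidation.

## Alternatives that were turned down

Alternative 1: C7=C8 is disconnected and formed by ring-closing metathesis with RuCl2(H2IMes)(PCy3)(=CHPh) (second-generation Grubbs catalyst) between a vinylsilane carbon C8 and a terminal olefin carbon C7. The silicon is tethered to the C4 oxygen, and the product is the seven-membered cyclic alkenylsiloxane A1. In its favour, the small ring forces silicon cis to C6, so that replacement of silicon by the C19 methyl with retention gives the E olefin with certainty. The unsaturated six-membered lactone of A1 would also allow C1 to be set by conjugate addition trans to C3. Against it, A1 is only a fragment: tether removal, methyl introduction, closure of ring A, and then the whole bridge between two halves still lie ahead. On the geometry of C7=C8 it is stronger in principle than the chosen route, which inherits that geometry from 4 and from the E-selectivity of an allylic oxidation. In its place the chosen strategy offers a terpene-derived chain with no tether steps, and it forms both lactones and the bridge in one step.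

Alternative 2: C6–C7 is disconnected. A dialkylborane (9-borabicyclo[3.3.1]nonane) hydroborates a C5=C6 vinyl group and palladium couples the C6 borane with a C7 alkenyl iodide, closing ring A and giving the nor-lactone silyl ether A2. In its favour, sp3–sp2 Suzuki macrocyclisation is dependable, the olefin geometry is fixed in the iodide, and the saturated C5–C6–C7 segment is formed directly. The chosen route needs a metathesis followed by a separate reduction at C13–C14, so on this point the alternative is stronger. A2 also keeps C15 as an enolisable CH2, so the bridge could be built by enolate alkylation anti to C14, which would set C15 under kinetic control. This too is stronger than the equilibration on which the chosen route depends. Against it, the chain must be assembled de novo, the hydroboration has to ignore the other olefins, lactone and epoxide must survive aqueous base, and a silyl group has to be put on and taken off. The two halves then have to be differentiated and joined in two further C–C bond formations. The chosen strategy instead uses one monomer and a symmetric homocoupling, and creates rings B and D together.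

Alternative 3: C3–C4 is disconnected. SmI2 couples a C3 aldehyde with a C4 methyl ketone of a geranylacetone-derived chain, closing ring A, and the C3 alkoxide then closes ring B to give the hydroxy nor-lactone A3. In its favour, it is the shortest way to rings A and B, and A3 again has a nucleophilic C15. Against it, C3 and C4 are both created in a 14-membered ketyl coupling, so the threo relationship and the sense relative to C1 rest on conformational preference across a large ring, with nothing in the reagent to enforce them. On step economy it is clearly stronger. The chosen route answers with reagent control of C3/C4 and C11/C12 (two asymmetric epoxidations) and substrate control of C1 in a five-membered ring, and concentrates its uncertainty in one late catalytic step.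

Key step: step 21

Remark on the chemistry: 36 is assumed to be the more stable C15 epimer of its lactone (C17 trans to C14), so that base equilibration can set this centre.

## Route

Step 1
Reactants: 1 1-bromo-3-methylbut-2-ene (prenyl bromide); 2 sodium benzenesulfinate
Product: 3 [(3-methylbut-2-en-1-yl)sulfonyl]benzene (prenyl phenyl sulfone)
Conditions: DMF, rt
Reagents that add atoms: none
Why: SN2 S-alkylation of the sulfinate by the allylic bromide gives the sulfone; no stereocentre is involved.

Step 2
Reactants: 4 neryl acetate, (2Z)-3,7-dimethylocta-2,6-dien-1-yl acetate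
Product: 5 (2Z,6E)-8-hydroxy-3,7-dimethylocta-2,6-dien-1-yl acetate
Conditions: SeO2 (0.3 equiv), t-BuOOH, salicylic acid (cat.), CH2Cl2, rt
Reagents that add atoms: tert-butyl hydroperoxide, CC(C)(C)OO (oxygen passed on through selenium dioxide, O=[Se]=O)
Why: SeO2 allylic oxidation (ene reaction, then [2,3]-shift) attacks the E-methyl group of the terminal olefin, while the 2,3-olefin is deactivated by the allylic acetate. This places C9 trans to C6 and so fixes the 7E geometry of the target.

Step 3
Reactants: 5 (2Z,6E)-8-hydroxy-3,7-dimethylocta-2,6-dien-1-yl acetate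
Product: 6 (2Z,6E)-8-bromo-3,7-dimethylocta-2,6-dien-1-yl acetate
Conditions: CBr4, PPh3, CH2Cl2, 0 °C
Reagents that add atoms: carbon tetrabromide, BrC(Br)(Br)Br
Why: Appel bromination of the primary allylic alcohol under neutral conditions should leave the acetate and both olefin geometries untouched.

Step 4
Reactants: 3 prenyl phenyl sulfone; 6 (2Z,6E)-8-bromo-3,7-dimethylocta-2,6-dien-1-yl acetate
Product: 7 (2Z,6E)-3,7,11-trimethyl-9-(phenylsulfonyl)dodeca-2,6,10-trien-1-yl acetate (racemic at the sulfonyl carbon C10)
Conditions: 3, n-BuLi, THF, –78 °C; then 6, –78 → –40 °C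
Reagents that add atoms: none
Why: α-Alkylation of the lithiated allylic sulfone by the allylic bromide (Julia-type terpenoid coupling) forms C9–C10; at –78 °C the stabilised anion should not attack the acetate.

Step 5
Reactants: 7 (2Z,6E)-3,7,11-trimethyl-9-(phenylsulfonyl)dodeca-2,6,10-trien-1-yl acetate
Product: 9 (2Z,6E)-farnesol, (2Z,6E)-3,7,11-trimethyldodeca-2,6,10-trien-1-ol, via lithium alkoxide 8 (not isolated)
Conditions: LiBHEt3 (4 equiv), THF, –78 → 0 °C; then PdCl2(dppp) (5 mol%), 0 °C → rt
Reagents that add atoms: none
Why: LiBHEt3 first cleaves the acetate, so that no allylic ester is left when palladium is added. Palladium-catalysed reductive desulfonylation of the allylic sulfone then delivers hydride to the less substituted terminus (C10) of the π-allyl intermediate and keeps C11=C12 in place.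

Step 6
Reactants: 9 (2Z,6E)-farnesol
Product: 10 [(2R,3S)-3-[(3E)-4,8-dimethylnona-3,7-dien-1-yl]-3-methyloxiran-2-yl]methanol (cis-epoxide; C3 R, C4 S in target numbering)
Conditions: Ti(OiPr)4 (0.5 equiv), D-(–)-diethyl tartrate (0.6 equiv), t-BuOOH, 4 Å MS, CH2Cl2, –25 °C
Reagents that add atoms: tert-butyl hydroperoxide, CC(C)(C)OO
Why: Sharpless asymmetric epoxidation touches only the allylic alcohol olefin, and the D-tartrate ligand directs oxygen to the face that gives the (2R,3S) epoxide. The lower selectivity usual for Z-allylic alcohols is corrected later, since the second catalyst-controlled epoxidation (step 10) turns the minor enantiomer into a separable diastereomer.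

Step 7
Reactants: 10 cis-epoxy alcohol; 11 diethyl malonate
Product: 13 ethyl (5S)-5-[(2S,5E)-2-hydroxy-6,10-dimethylundeca-5,9-dien-2-yl]-2-oxooxolane-3-carboxylate (both epimers at the ester-bearing carbon), via terminal epoxide 12 (not isolated)
Conditions: NaOEt (3 equiv), 11 (3 equiv), EtOH, 75 °C; then AcOH
Reagents that add atoms: none
Why: Payne rearrangement (the C2 alkoxide opens the epoxide at C3 with inversion) is followed by trapping: the malonate anion attacks only the terminal epoxide 12 at C2, and the C3 alkoxide closes the five-membered lactone onto one ester. This forms C1–C2 and gives C3 as S (inversion) and C4 as S (retention), the threo diol pattern of the target.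

Step 8
Reactants: 13 ethyl 2-oxooxolane-3-carboxylate derivative
Product: 14 (5S)-5-[(2S,5E)-2-hydroxy-6,10-dimethylundeca-5,9-dien-2-yl]oxolan-2-one
Conditions: LiCl, DMSO, H2O, 140 °C
Reagents that add atoms: none
Why: Krapcho dealkoxycarbonylation of the β-dicarbonyl unit under neutral conditions removes the stereo-undefined ester without touching the tertiary alcohol or the olefins.

Step 9
Reactants: 14 hydroxy lactone
Product: 15 (5S)-5-[(2S,5E,9E)-2,11-dihydroxy-6,10-dimethylundeca-5,9-dien-2-yl]oxolan-2-one
Conditions: SeO2 (0.3 equiv), t-BuOOH, salicylic acid (cat.), CH2Cl2, rt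
Reagents that add atoms: tert-butyl hydroperoxide, CC(C)(C)OO (oxygen passed on through selenium dioxide, O=[Se]=O)
Why: SeO2 allylic oxidation again selects the E-methyl group of the terminal isopropylidene unit, the usual site in farnesyl-type chains, and so places the new C13 hydroxyl trans to C10.

Step 10
Reactants: 15 allylic alcohol
Product: 16 (5S)-5-[(2S,5E)-2-hydroxy-8-[(2S,3S)-3-(hydroxymethyl)-3-methyloxiran-2-yl]-6-methyloct-5-en-2-yl]oxolan-2-one
Conditions: Ti(OiPr)4 (0.1 equiv), L-(+)-diethyl tartrate (0.12 equiv), t-BuOOH, 4 Å MS, CH2Cl2, –20 °C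
Reagents that add atoms: tert-butyl hydroperoxide, CC(C)(C)OO
Why: Sharpless asymmetric epoxidation of the E-2-methyl allylic alcohol with the L-tartrate ligand should give the (11S,12S) epoxide. It leaves C7=C8 alone because only the olefin next to the primary hydroxyl is bound to titanium.

Step 11
Reactants: 16 epoxy alcohol
Product: 17 (5S)-5-[(2S,5E)-8-[(2S,3R)-3-formyl-3-methyloxiran-2-yl]-2-hydroxy-6-methyloct-5-en-2-yl]oxolan-2-one
Conditions: Dess–Martin periodinane, NaHCO3, CH2Cl2, 0 °C → rt
Reagents that add atoms: none
Why: Dess–Martin oxidation of the primary alcohol; the aldehyde has no α-hydrogen (C12 is quaternary), so it cannot epimerise, and the tertiary C4 hydroxyl is inert.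

Step 12
Reactants: 17 epoxy aldehyde
Product: 18 (5S)-5-[(2S,5E)-8-[(2S,3S)-3-ethenyl-3-methyloxiran-2-yl]-2-hydroxy-6-methyloct-5-en-2-yl]oxolan-2-one
Conditions: Ph3PCH3Br, KN(SiMe3)2, THF, –78 → 0 °C (ylide preformed), then 17
Reagents that add atoms: methyltriphenylphosphonium bromide, C[P+](c1ccccc1)(c1ccccc1)c1ccccc1.[Br-]
Why: Wittig methylenation of the aldehyde; the ylide is too weak a base to deprotonate the lactone or the tertiary alcohol, and the aldehyde reacts far faster than the lactone carbonyl.

Step 13
Reactants: 19 diphenyl diselenide; 20 1,2-dibromoethane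
Product: 21 (2-bromoethyl)(phenyl)selane
Conditions: 19, NaBH4, EtOH, 0 °C; then 20 (5 equiv), 0 °C → rt
Reagents that add atoms: none
Why: Reduction of the Se–Se bond gives the selenolate, which is alkylated once by the excess dibromide (SN2).

Step 14
Reactants: 18 vinyl epoxide lactone; 21 (2-bromoethyl)(phenyl)selane
Product: 22 (3S,5S)-5-[(2S,5E)-8-[(2S,3S)-3-ethenyl-3-methyloxiran-2-yl]-2-hydroxy-6-methyloct-5-en-2-yl]-3-[2-(phenylselanyl)ethyl]oxolan-2-one
Conditions: LiN(iPr)2 (2.2 equiv), THF, –78 °C; then 21, HMPA, –78 → –30 °C
Reagents that add atoms: none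
Why: The alkoxide–enolate dianion is alkylated at C1 on the face anti to the bulky C3 substituent, the normal course for 5-substituted γ-lactone enolates, so C14 is placed trans to C4 as in the target. The neighbouring selenium activates the bromide towards substitution.

Step 15
Reactants: 22 selenide
Product: 23 (3S,5S)-3-ethenyl-5-[(2S,5E)-8-[(2S,3S)-3-ethenyl-3-methyloxiran-2-yl]-2-hydroxy-6-methyloct-5-en-2-yl]oxolan-2-one
Conditions: NaIO4, NaHCO3, MeOH/THF/H2O, 0 °C → rt
Reagents that add atoms: none
Why: Oxidation to the selenoxide and syn-elimination at room temperature; the only β-hydrogens are on C14, so the vinyl group is the sole product. The near-neutral medium should keep the C1 stereocentre and prevent migration of the olefin into conjugation.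

Step 16
Reactants: 23 diene
Product: 24 γ-lactone (C15 carbonyl to O3) of (1S,3S,4S,7E,11S,12S)-11,12-epoxy-3,4-dihydroxy-4,8,12-trimethylcyclotetradeca-7,13-diene-1-carboxylic acid (C13=C14 as formed, E or Z)
Conditions: RuCl2(H2IMes)(PCy3)(=CHPh) (second-generation Grubbs catalyst, 10 mol%), 1,4-benzoquinone (20 mol%), CH2Cl2 (1 mM), 40 °C
Reagents that add atoms: none
Why: Ring-closing metathesis of the two monosubstituted vinyl groups closes the 14-membered ring A at C13=C14. The trisubstituted C7=C8 is too hindered to compete, and a six-membered ring through C8 is impossible because C10 and C13 are trans on the epoxide; benzoquinone suppresses ruthenium hydride isomerisation.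

Step 17
Reactants: 24 macrocyclic diene
Product: 25 γ-lactone (C15 carbonyl to O3) of (1R,3S,4S,7E,11S,12S)-11,12-epoxy-3,4-dihydroxy-4,8,12-trimethylcyclotetradec-7-ene-1-carboxylic acid
Conditions: 2-nitrobenzenesulfonohydrazide, Et3N, THF/i-PrOH, rt
Reagents that add atoms: none
Why: Diimide generated in situ reduces the 1,2-disubstituted C13=C14 much faster than the trisubstituted C7=C8, and as a metal-free reductant it cannot hydrogenolyse the allylic epoxide.

Step 18
Reactants: 25 γ-lactone
Product: 26 lactol of 25 (C15 hemiacetal carbon bound to O3; both anomers)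
Conditions: iBu2AlH (2.5 equiv), CH2Cl2, –78 °C; aq. KNaC4H4O6
Reagents that add atoms: none
Why: Partial reduction of the lactone stops at the aluminium hemiacetal at –78 °C; one extra equivalent is consumed by the tertiary hydroxyl, and the epoxide is inert at this temperature.

Step 19
Reactants: 26 lactol; 27 dimethyl (1-diazo-2-oxopropyl)phosphonate
Product: 28 (1R,3S,4S,7E,11S,12S)-11,12-epoxy-1-ethynyl-4,8,12-trimethylcyclotetradec-7-ene-3,4-diol
Conditions: K2CO3, MeOH, 0 °C → rt
Reagents that add atoms: none
Why: Seyferth–Gilbert homologation in the Ohira–Bestmann form acts on the open hydroxy aldehyde in equilibrium with the lactol and turns C15 into the alkyne carbon while freeing the C3 hydroxyl. The low concentration of open aldehyde and the mild base should preserve C1.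

Step 20
Reactants: 28 alkynyl diol (two molecules)
Product: 29 1,4-bis[(1R,3S,4S,7E,11S,12S)-11,12-epoxy-3,4-dihydroxy-4,8,12-trimethylcyclotetradec-7-en-1-yl]buta-1,3-diyne
Conditions: CuCl (20 mol%), TMEDA, O2 (1 atm), acetone, rt
Reagents that add atoms: none
Why: Glaser–Hay oxidative homocoupling of the terminal alkyne forms C17–C17'; free hydroxyls, epoxides and isolated olefins are tolerated under these neutral conditions.

Step 21
Reactants: 29 diyne tetraol; 30 carbon monoxide (two molecules)
Product: 32 C2-symmetric (15E,15'E)-diene bis-lactone (rings A to D complete; C15=C17 and C15'=C17'; no hydroxyl on C15'), via mono-lactone enyne 31 (not isolated)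
Conditions: PdCl2(PPh3)2 (10 mol%), anhydrous SnCl2 (10 mol%), CO (7 bar), MeCN, 60 °C
Reagents that add atoms: none
Why: Proposed new method: divalent palladium, the C3 hydroxyl and CO give an alkoxycarbonylpalladium chloride, which adds syn across the neighbouring triple bond so that C16 bonds to C15 and palladium to C17; protonolysis of the alkenyl–palladium bond by the HCl released in the first stage returns the catalyst, and the same sequence then runs from the C3' hydroxyl on the second alkyne. The closest known reaction type is the palladium-catalysed cyclocarbonylation of but-3-yn-1-ols and pent-4-yn-1-ols to α-methylene lactones; a conjugated diyne reacting twice has not been shown. Ring B and ring D each close by a 6-exo-dig acylpalladation. No stereocentre is formed; syn addition and protonolysis with retention make both alkylidene groups E. The step needs the carbonyl on C15 and C15' and not on C17 and C17': the six-membered ring secures this, since the alkoxycarbonyl group on O3 can reach C17 only through a seven-membered ring, and the tertiary C4 hydroxyl could reach C15 only through a seven-membered ring as well. It also needs the epoxides to survive the weakly acidic, tin-containing medium, hence the low loading, the dry SnCl2 and the lowest temperature at which turnover is seen.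

Step 22
Reactants: 32 (E,E)-diene bis-lactone
Product: 34 (15E,15'S)-15'-hydroxy enoate bis-lactone (C15=C17 retained; C15' bears OH anti to C14'), via ketene silyl acetal 33 (not isolated)
Conditions: [(Ph3P)CuH]6 (5 mol%), PhMe2SiH (1.05 equiv), toluene, 0 °C; then dimethyldioxirane (1.0 equiv), acetone/CH2Cl2, –78 °C; then Bu4NF, AcOH, THF, 0 °C
Reagents that add atoms: dimethyldioxirane, CC1(C)OO1
Why: Copper hydride catalysed 1,4-hydrosilylation puts hydride on the unhindered β-carbon C17'; the dienedioate is more electrophilic than the isolated enoate left behind, so one equivalent of silane should stop at 33. Rubottom oxidation of the electron-rich ketene acetal at –78 °C is much faster than epoxidation of the trisubstituted olefins, and the oxidant approaches anti to the pseudo-axial C14', which gives 15'S.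

Step 23
Reactants: 34 hydroxy enoate bis-lactone
Product: 35 15-epi-36, the (15R) epimer (C17 cis to C14), possibly accompanied by 36
Conditions: [(Ph3P)CuH]6 (5 mol%), PhMe2SiH (1.5 equiv), t-BuOH (3 equiv), toluene, rt
Reagents that add atoms: none
Why: Copper hydride conjugate reduction of the remaining alkylidene lactone with in situ protonation by t-BuOH; kinetic protonation of the enolate anti to C14 should favour the 15R epimer, and the epoxides, isolated olefins and the α-hydroxy lactone are not reduced.

Step 24
Reactants: 35 15-epi-36
Product: 36 target CNP0186476.4, (1R,3S,4S,7E,11S,12S,15S,1'R,3'S,4'S,7'E,11'S,12'S,15'S)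
Conditions: DBU (0.3 equiv), toluene, 60 °C
Reagents that add atoms: none
Why: Base-mediated epimerisation through the lactone enolate should lead to the trans arrangement of C17 and C14 that is generally preferred for 3,4-disubstituted six-membered lactones. C15' is quaternary and cannot epimerise, and a non-nucleophilic amidine avoids lactone opening.

## Compound list

1 | 1-bromo-3-methylbut-2-ene (prenyl bromide) | CC(C)=CCBr | starting material
2 | sodium benzenesulfinate | [Na+].[O-]S(=O)c1ccccc1 | starting material
3 | [(3-methylbut-2-en-1-yl)sulfonyl]benzene | CC(C)=CCS(=O)(=O)c1ccccc1 | intermediate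
4 | neryl acetate, (2Z)-3,7-dimethylocta-2,6-dien-1-yl acetate | CC(C)=CCC/C(C)=C\COC(C)=O | starting material
5 | (2Z,6E)-8-hydroxy-3,7-dimethylocta-2,6-dien-1-yl acetate | OC/C(C)=C/CC/C(C)=C\COC(C)=O | intermediate
6 | (2Z,6E)-8-bromo-3,7-dimethylocta-2,6-dien-1-yl acetate | BrC/C(C)=C/CC/C(C)=C\COC(C)=O | intermediate
7 | (2Z,6E)-3,7,11-trimethyl-9-(phenylsulfonyl)dodeca-2,6,10-trien-1-yl acetate | CC(=O)OC/C=C(C)\CC/C=C(C)/CC(S(=O)(=O)c1ccccc1)C=C(C)C | intermediate
8 | lithium (2Z,6E)-3,7,11-trimethyl-9-(phenylsulfonyl)dodeca-2,6,10-trien-1-olate | [Li+].[O-]C/C=C(C)\CC/C=C(C)/CC(S(=O)(=O)c1ccccc1)C=C(C)C | intermediate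
9 | (2Z,6E)-farnesol | OC/C=C(C)\CC/C=C(C)/CCC=C(C)C | intermediate
10 | [(2R,3S)-3-[(3E)-4,8-dimethylnona-3,7-dien-1-yl]-3-methyloxiran-2-yl]methanol | OC[C@H]1O[C@@]1(C)CC/C=C(C)/CCC=C(C)C | intermediate
11 | diethyl malonate | CCOC(=O)CC(=O)OCC | starting material
12 | (2S,5E)-6,10-dimethyl-2-[(2S)-oxiran-2-yl]undeca-5,9-dien-2-ol (as its sodium alkoxide) | C1O[C@@H]1[C@@](C)(O)CC/C=C(C)/CCC=C(C)C | intermediate
13 | ethyl (5S)-5-[(2S,5E)-2-hydroxy-6,10-dimethylundeca-5,9-dien-2-yl]-2-oxooxolane-3-carboxylate | CCOC(=O)C1C[C@H](OC1=O)[C@@](C)(O)CC/C=C(C)/CCC=C(C)C | intermediate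
14 | (5S)-5-[(2S,5E)-2-hydroxy-6,10-dimethylundeca-5,9-dien-2-yl]oxolan-2-one | O=C1CC[C@H](O1)[C@@](C)(O)CC/C=C(C)/CCC=C(C)C | intermediate
15 | (5S)-5-[(2S,5E,9E)-2,11-dihydroxy-6,10-dimethylundeca-5,9-dien-2-yl]oxolan-2-one | O=C1CC[C@H](O1)[C@@](C)(O)CC/C=C(C)/CC/C=C(C)/CO | intermediate
16 | (5S)-5-[(2S,5E)-2-hydroxy-8-[(2S,3S)-3-(hydroxymethyl)-3-methyloxiran-2-yl]-6-methyloct-5-en-2-yl]oxolan-2-one | O=C1CC[C@H](O1)[C@@](C)(O)CC/C=C(C)/CC[C@@H]1O[C@@]1(C)CO | intermediate
17 | (5S)-5-[(2S,5E)-8-[(2S,3R)-3-formyl-3-methyloxiran-2-yl]-2-hydroxy-6-methyloct-5-en-2-yl]oxolan-2-one | O=C1CC[C@H](O1)[C@@](C)(O)CC/C=C(C)/CC[C@@H]1O[C@@]1(C)C=O | intermediate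
18 | (5S)-5-[(2S,5E)-8-[(2S,3S)-3-ethenyl-3-methyloxiran-2-yl]-2-hydroxy-6-methyloct-5-en-2-yl]oxolan-2-one | O=C1CC[C@H](O1)[C@@](C)(O)CC/C=C(C)/CC[C@@H]1O[C@@]1(C)C=C | intermediate
19 | diphenyl diselenide | c1ccc(cc1)[Se][Se]c1ccccc1 | starting material
20 | 1,2-dibromoethane | BrCCBr | starting material
21 | (2-bromoethyl)(phenyl)selane | BrCC[Se]c1ccccc1 | intermediate
22 | (3S,5S)-5-[(2S,5E)-8-[(2S,3S)-3-ethenyl-3-methyloxiran-2-yl]-2-hydroxy-6-methyloct-5-en-2-yl]-3-[2-(phenylselanyl)ethyl]oxolan-2-one | O=C1[C@H](CC[Se]c2ccccc2)C[C@H](O1)[C@@](C)(O)CC/C=C(C)/CC[C@@H]1O[C@@]1(C)C=C | intermediate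
23 | (3S,5S)-3-ethenyl-5-[(2S,5E)-8-[(2S,3S)-3-ethenyl-3-methyloxiran-2-yl]-2-hydroxy-6-methyloct-5-en-2-yl]oxolan-2-one | O=C1[C@H](C=C)C[C@H](O1)[C@@](C)(O)CC/C=C(C)/CC[C@@H]1O[C@@]1(C)C=C | intermediate
24 | γ-lactone (C15 to O3) of (1S,3S,4S,7E,11S,12S)-11,12-epoxy-3,4-dihydroxy-4,8,12-trimethylcyclotetradeca-7,13-diene-1-carboxylic acid | O=C1O[C@H]2C[C@H]1C=C[C@]3(C)O[C@H]3CC/C(C)=C/CC[C@]2(C)O | intermediate
25 | γ-lactone (C15 to O3) of (1R,3S,4S,7E,11S,12S)-11,12-epoxy-3,4-dihydroxy-4,8,12-trimethylcyclotetradec-7-ene-1-carboxylic acid | O=C1O[C@H]2C[C@H]1CC[C@]3(C)O[C@H]3CC/C(C)=C/CC[C@]2(C)O | intermediate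
26 | lactol of 25 (C15 hemiacetal to O3, anomer mixture) | OC1O[C@H]2C[C@H]1CC[C@]3(C)O[C@H]3CC/C(C)=C/CC[C@]2(C)O | intermediate
27 | dimethyl (1-diazo-2-oxopropyl)phosphonate | COP(=O)(OC)C(=[N+]=[N-])C(C)=O | starting material
28 | (1R,3S,4S,7E,11S,12S)-11,12-epoxy-1-ethynyl-4,8,12-trimethylcyclotetradec-7-ene-3,4-diol | C/C1=C\CC[C@](C)(O)[C@@H](O)C[C@@H](CC[C@]2(C)O[C@H]2CC1)C#C | intermediate
29 | 1,4-bis[(1R,3S,4S,7E,11S,12S)-11,12-epoxy-3,4-dihydroxy-4,8,12-trimethylcyclotetradec-7-en-1-yl]buta-1,3-diyne | C/C1=C\CC[C@](C)(O)[C@@H](O)C[C@@H](CC[C@]2(C)O[C@H]2CC1)C#CC#C[C@@H](C[C@@H]3O)CC[C@]1(C)O[C@H]1CC/C(C)=C/CC[C@]3(C)O | intermediate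
30 | carbon monoxide | [C-]#[O+] | starting material
31 | mono-lactone enyne (ring B closed, (15E)-alkylidene; second half still alkynyl diol) | C/C1=C\CC[C@](C)(O)[C@@H]2C[C@@H](CC[C@]3(C)O[C@H]3CC1)/C(=C\C#C[C@@H](C[C@@H]4O)CC[C@]5(C)O[C@H]5CC/C(C)=C/CC[C@]4(C)O)C(=O)O2 | intermediate
32 | C2-symmetric (15E,15'E)-diene bis-lactone | C/C1=C\CC[C@](C)(O)[C@@H]2C[C@@H](CC[C@]3(C)O[C@H]3CC1)/C(=C\C=C1\C(=O)O[C@H]3C[C@H]1CC[C@]1(C)O[C@H]1CC/C(C)=C/CC[C@]3(C)O)C(=O)O2 | intermediate
33 | dimethylphenylsilyl ketene acetal of the primed lactone (C15'=C16'), (15E)-enoate retained | C/C1=C\CC[C@](C)(O)[C@@H]2C[C@@H](CC[C@]3(C)O[C@H]3CC1)/C(=C\CC4=C(O[Si](C)(C)c5ccccc5)O[C@H]6C[C@H]4CC[C@]7(C)O[C@H]7CC/C(C)=C/CC[C@]6(C)O)C(=O)O2 | intermediate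
34 | (15E,15'S)-15'-hydroxy enoate bis-lactone (15,17-didehydro-36) | C/C1=C\CC[C@](C)(O)[C@@H]2C[C@@H](CC[C@]3(C)O[C@H]3CC1)/C(=C\C[C@@]1(O)C(=O)O[C@H]3C[C@H]1CC[C@]1(C)O[C@H]1CC/C(C)=C/CC[C@]3(C)O)C(=O)O2 | intermediate
35 | 15-epi-36, (15R) | C/C1=C\CC[C@](C)(O)[C@@H]2C[C@@H](CC[C@]3(C)O[C@H]3CC1)[C@@H](CC[C@@]1(O)C(=O)O[C@H]3C[C@H]1CC[C@]1(C)O[C@H]1CC/C(C)=C/CC[C@]3(C)O)C(=O)O2 | intermediate
36 | CNP0186476.4, (1R,3S,4S,7E,11S,12S,15S,1'R,3'S,4'S,7'E,11'S,12'S,15'S) | C/C1=C\CC[C@](C)(O)[C@@H]2C[C@@H](CC[C@]3(C)O[C@H]3CC1)[C@H](CC[C@@]1(O)C(=O)O[C@H]3C[C@H]1CC[C@]1(C)O[C@H]1CC/C(C)=C/CC[C@]3(C)O)C(=O)O2 | target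

## Step count and least certain steps

Total step count: 24. Longest linear sequence: 22 steps (from 4 to 36 through steps 2–12 and 14–24).

Step 21 (key step, proposed new method). The most likely failures are three. The second cyclocarbonylation may stall on the electron-poor enyne 31. The C3 hydroxyl may add directly to the palladium-activated alkyne (5-exo oxypalladation to an enol ether) instead of passing through the alkoxycarbonyl complex. The epoxides may be opened by chloride in the weakly acidic, tin-containing medium. The fallback uses known chemistry and gives up the diyne; it sets out from 28 and comes back at 35. Compound 28, a terminal pent-4-yn-1-ol-type alkynol and thus the documented substrate class, is cyclocarbonylated with PdCl2(PPh3)2, SnCl2 and CO to the α-methylene lactone F1. SmI2 with t-BuOH then couples two molecules of F1 through their β-carbons (reductive tail-to-tail dimerisation of acrylates) and forms C17–C17'. Protonation of both samarium enolates anti to C14 gives the saturated bis-lactone F2. After deprotonation of the tertiary hydroxyls, one further equivalent of KN(SiMe3)2 and 2-(phenylsulfonyl)-3-phenyloxaziridine hydroxylate one lactone enolate anti to C14'. The mono-hydroxylated product is 35, which continues with step 24.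

Step 24 (epimerisation at C15). The equilibrium may not lie on the side of 36, because the trans-1,3 fusion forces one ring substituent into an axial position and the energy difference between the C15 epimers is then small. Slow acyl transfer to the C15' or C4 hydroxyl is a second risk. Kinetic attack on a C15 enolate always comes anti to C14, so C15 can be set kinetically only by forming C15–C17 on the enolate; the fallback therefore changes the bond that is made. It sets out from 28 and comes back at 36. Anti-Markovnikov hydroboration of the alkyne (Cy2BH, then NaBO3) and oxidation of the resulting six-membered lactol (PhI(OAc)2, TEMPO) give the nor-lactone F3, which has the constitution and configuration of A3. Its enolate (LiN(iPr)2, with the hydroxyl as alkoxide) is alkylated twice by ethane-1,2-diyl bis(trifluoromethanesulfonate), each time anti to C14. This gives the bis-lactone F4, in which both α-carbons have the configuration of C15 in 36. Enolisation of one lactone of F4 (KN(SiMe3)2) and hydroxylation with 2-(phenylsulfonyl)-3-phenyloxaziridine anti to C14' give 36.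

Step 7 (Payne rearrangement with malonate trapping). The rearrangement equilibrium lies on the side of 10, and malonate is a weaker nucleophile than the thiolates normally used, so ethanolysis of 12 or slow conversion may compete. The fallback sets out from 10 and comes back at 13. Payne rearrangement with thiolate trapping (PhSH, NaOH, t-BuOH/H2O) gives the phenylthio diol F5. S-methylation with Me3OBF4 gives the sulfonium salt F6, and NaH closes it to the terminal epoxide 12, which is now isolated. Compound 12 is then opened by the sodium salt of 11 (NaH, THF/DMF) to give 13.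

Step 14 (enolate alkylation with 21). Substitution may be slow next to competing elimination of 21 to phenyl vinyl selenide or proton transfer to the enolate, leaving 18 unchanged. The fallback replaces substitution by conjugate addition; it sets out from 18 and comes back at 23. The dianion of 18 (LiN(iPr)2) adds to phenyl vinyl sulfoxide, again anti to the C3 substituent, to give the sulfoxide F7. Thermal syn-elimination (toluene, 110 °C, CaCO3, trimethyl phosphite as sulfenic acid trap) then gives 23.

## Further compounds

F1 | step 21 | α-methylene six-membered lactone of the monomer (ring B closed, C15=C17 exocyclic methylene) | C/C1=C\CC[C@](C)(O)[C@@H]2C[C@@H](CC[C@]3(C)O[C@H]3CC1)C(=C)C(=O)O2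
F2 | step 21 | (15R,15'R)-15'-deoxy bis-lactone (C17 cis to C14 in both halves) | C/C1=C\CC[C@](C)(O)[C@@H]2C[C@@H](CC[C@]3(C)O[C@H]3CC1)[C@@H](CC[C@H]1C(=O)O[C@H]3C[C@H]1CC[C@]1(C)O[C@H]1CC/C(C)=C/CC[C@]3(C)O)C(=O)O2
F3 | step 24 | nor-lactone (six-membered lactone with C15 as CH2; same structure as A3) | C/C1=C\CC[C@](C)(O)[C@@H]2C[C@@H](CC[C@]3(C)O[C@H]3CC1)CC(=O)O2
F4 | step 24 | (15S,15'S)-15'-deoxy bis-lactone (C17 trans to C14 in both halves) | C/C1=C\CC[C@](C)(O)[C@@H]2C[C@@H](CC[C@]3(C)O[C@H]3CC1)[C@H](CC[C@@H]1C(=O)O[C@H]3C[C@H]1CC[C@]1(C)O[C@H]1CC/C(C)=C/CC[C@]3(C)O)C(=O)O2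
F5 | step 7 | (2R,3S,6E)-3,7,11-trimethyl-1-(phenylsulfanyl)dodeca-6,10-diene-2,3-diol | O[C@@H](CSc1ccccc1)[C@@](C)(O)CC/C=C(C)/CCC=C(C)C
F6 | step 7 | S-methyl sulfonium tetrafluoroborate of F5 | C[S+](C[C@H](O)[C@@](C)(O)CC/C=C(C)/CCC=C(C)C)c1ccccc1.F[B-](F)(F)F
F7 | step 14 | (3S,5S)-5-[(2S,5E)-8-[(2S,3S)-3-ethenyl-3-methyloxiran-2-yl]-2-hydroxy-6-methyloct-5-en-2-yl]-3-[2-(phenylsulfinyl)ethyl]oxolan-2-one | O=C1[C@H](CCS(=O)c2ccccc2)C[C@H](O1)[C@@](C)(O)CC/C=C(C)/CC[C@@H]1O[C@@]1(C)C=C
A1 | alternative 1 | seven-membered cyclic alkenylsiloxane with C7=C8, silicon cis to C6 | C[C@@]1(O[Si](C)(C)/C(CC[C@@H]2O[C@@]2(C)CO[Si](C)(C)C(C)(C)C)=C\CC1)[C@@H]3CC=CC(=O)O3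
A2 | alternative 2 | ring A/B nor-lactone as its C4 triethylsilyl ether | C/C1=C\CC[C@](C)(O[Si](CC)(CC)CC)[C@@H]2C[C@@H](CC[C@]3(C)O[C@H]3CC1)CC(=O)O2
A3 | alternative 3 | ring A/B hydroxy nor-lactone | C/C1=C\CC[C@](C)(O)[C@@H]2C[C@@H](CC[C@]3(C)O[C@H]3CC1)CC(=O)O2
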